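**Retrosynthetic overview**
1. Target 29 ⇐ one global hydrogenolysis of the O-protected trimer 28 (benzyl ethers, diphenylmethylene ketals).
2. Upper 4β→6 (3,4-cis) bond: 28 ⇐ ketone 27 ⇐ semipinacol 1,2-aryl shift (C3→C4) in tertiary carbinol 26; 26 ⇐ aryllithium from bromo dimer 22 + flavan-3-one 24.
3. Lower 4α→6 (3,4-trans) bond: 22 ⇐ 21 ⇐ Friedel–Crafts opening of flav-3-ene epoxide 16 by the all-cis unit A 20.
4. 20 and 24 ⇐ the same epoxide 16 (4-OBn or 4-SBn alcohol → 3-ketone; β-face hydride gives all-cis unit A); 16 ⇐ flav-3-ene 15.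
5. 15 ⇐ catechol (ring A, present from the start), propiolic acid (C2–C4; pyran ring C closed by hydroarylation) and 4-bromophenol (ring B, attached last by asymmetric boronate addition, which sets C2).

Conventions: flavan numbering (O1, C2–C4, ring A C4a–C8a, ring B primed); α is the face of the 2-aryl group, β the opposite face; units are C (upper), B (middle), A (lower, 3,4-diol). Oritin = (2R,3S)-7,8,4′-trihydroxyflavan-3-ol; epioritin-4α-ol = (2R,3R,4R)-7,8,4′-trihydroxyflavan-3,4-diol.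

Assumption: in step 8 the (2S,3S)-configured catalyst is taken to give (2S)-15; if the sense of induction is the reverse, its (2R,3R)-enantiomer is used.

**Step 1**
Reactants: 1 catechol
Product: 2 2,2-diphenyl-1,3-benzodioxole
Conditions: Ph2CCl2 (1.1 equiv), neat, 160 °C, 30 min
Reagents that add atoms: dichlorodiphenylmethane, ClC(Cl)(c1ccccc1)c1ccccc1
Why: Thermal ketalisation of the catechol with the gem-dichloride gives the diphenylmethylene ketal, which is removable by hydrogenolysis and carries no acidic C–H for the next step.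

**Step 2**
Reactants: 2 2,2-diphenyl-1,3-benzodioxole
Product: 5 2,2-diphenyl-1,3-benzodioxol-4-ol, via aryllithium 3 (not isolated), via dimethyl arylboronate 4 (not isolated)
Conditions: n-BuLi, THF, 0 °C to rt; B(OMe)3, −78 °C to rt; AcOH, 30% H2O2, 0 °C
Reagents that add atoms: hydrogen peroxide, OO
Why: Directed ortho-metalation beside the ketal oxygen (the two ortho positions are equivalent), borylation and boronate oxidation install the third ring-A oxygen, the future O1.

**Step 3**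
Reactants: 5 2,2-diphenyl-1,3-benzodioxol-4-ol, 6 propiolic acid
Product: 7 2,2-diphenyl-1,3-benzodioxol-4-yl propiolate
Conditions: DCC, CH2Cl2, 0 °C
Reagents that add atoms: none
Why: Carbodiimide (Steglich-type) esterification ties the three-carbon unit to the phenol oxygen so that the later C–C bond can only form at the ortho position.

**Step 4**
Reactants: 7 2,2-diphenyl-1,3-benzodioxol-4-yl propiolate
Product: 8 7,8-(diphenylmethylenedioxy)coumarin
Conditions: PtCl4 (5 mol %), 1,4-dioxane/ClCH2CH2Cl, rt to 60 °C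
Reagents that add atoms: none
Why: Lewis-acid-catalysed intramolecular 6-endo hydroarylation of the aryl alkynoate at the single free ortho position (para to a ketal oxygen) closes pyran ring C.

**Step 5**
Reactants: 8 7,8-(diphenylmethylenedioxy)coumarin
Product: 10 2-ethoxy-7,8-(diphenylmethylenedioxy)-2H-chromene, via lactol 9 (not isolated)
Conditions: i-Bu2AlH, CH2Cl2, −78 °C; aq. KNaC4H4O6 (potassium sodium tartrate) work-up; EtOH, pyridinium p-toluenesulfonate (cat.), rt
Reagents that add atoms: ethanol, CCO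
Why: Partial hydride reduction of the lactone gives the lactol, and acid-catalysed acetalisation through the benzopyrylium ion gives the racemic chromene acetal.

**Step 6**
Reactants: 11 4-bromophenol
Product: 12 1-(benzyloxy)-4-bromobenzene
Conditions: BnBr, K2CO3, acetone, reflux
Reagents that add atoms: benzyl bromide, BrCc1ccccc1
Why: Williamson etherification protects the ring-B phenol as a hydrogenolysable ether.

**Step 7**
Reactants: 12 1-(benzyloxy)-4-bromobenzene
Product: 14 diethyl [4-(benzyloxy)phenyl]boronate, via arylmagnesium bromide 13 (not isolated)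
Conditions: Mg, THF, reflux; B(OEt)3, −78 °C to rt; HCl (1 equiv, Et2O), filter, distil
Reagents that add atoms: triethyl borate, CCOB(OCC)OCC
Why: Magnesium insertion into the C–Br bond and borylation with the trialkyl borate give the aryl boronate needed for step 8.

**Step 8**
Reactants: 10 2-ethoxy-7,8-(diphenylmethylenedioxy)-2H-chromene, 14 diethyl [4-(benzyloxy)phenyl]boronate
Product: 15 (2S)-4′-benzyloxy-7,8-(diphenylmethylenedioxy)flav-3-ene
Conditions: (2S,3S)-4-(dibenzylamino)-2,3-dihydroxy-4-oxobutanoic acid (5 mol %), Yb(OTf)3 (5 mol %), EtOAc, −20 °C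
Reagents that add atoms: none
Why: The racemic acetal ionises to the achiral benzopyrylium ion and the aryl group is delivered from the boronate bound to the chiral hydroxy acid (catalytic asymmetric boronate addition to a chromene acetal), which sets C2, the only catalyst-controlled stereocentre of the route.

**Step 9**
Reactants: 15 (2S)-4′-benzyloxy-7,8-(diphenylmethylenedioxy)flav-3-ene
Product: 16 (2R,3S,4S)-4′-benzyloxy-7,8-(diphenylmethylenedioxy)-3,4-epoxyflavan
Conditions: dimethyldioxirane (1.1 equiv, in acetone), CH2Cl2, −40 °C; evaporate at or below 0 °C; crude 16 kept as a CH2Cl2 solution at −78 °C and used the same day in steps 10, 14 and 16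
Reagents that add atoms: dimethyldioxirane, CC1(C)OO1
Why: Dioxirane epoxidation of the chromene double bond occurs on the β-face, opposite the 2-aryl group, under neutral conditions with acetone as the only co-product, so the acid-labile benzylic epoxide is obtained clean enough to be used without purification.

**Step 10**
Reactants: 16 (2R,3S,4S)-4′-benzyloxy-7,8-(diphenylmethylenedioxy)-3,4-epoxyflavan
Product: 17 (2R,3S,4R)-4,4′-bis(benzyloxy)-7,8-(diphenylmethylenedioxy)flavan-3-ol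
Conditions: BnOH (10 equiv), NaH (0.2 equiv), THF, 0 °C to rt
Reagents that add atoms: benzyl alcohol, OCc1ccccc1
Why: Benzyl oxide opens the epoxide by SN2 at benzylic C4 (trans-diaxial epoxide opening with inversion), giving the 3β-OH and 4α-OBn groups.

**Step 11**
Reactants: 17 (2R,3S,4R)-4,4′-bis(benzyloxy)-7,8-(diphenylmethylenedioxy)flavan-3-ol
Product: 18 (2R,4R)-4,4′-bis(benzyloxy)-7,8-(diphenylmethylenedioxy)flavan-3-one
Conditions: Dess–Martin periodinane, wet CH2Cl2, rt
Reagents that add atoms: none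
Why: Dess–Martin oxidation under near-neutral conditions gives the 3-ketone without enolisation, so the 2,4-cis stereocentres are kept.

**Step 12**
Reactants: 18 (2R,4R)-4,4′-bis(benzyloxy)-7,8-(diphenylmethylenedioxy)flavan-3-one
Product: 19 (2R,3R,4R)-4,4′-bis(benzyloxy)-7,8-(diphenylmethylenedioxy)flavan-3-ol
Conditions: LiBH(s-Bu)3, THF, −78 °C
Reagents that add atoms: none
Why: The bulky hydride attacks from the β-face, opposite the 2-aryl and 4-benzyloxy groups (substrate-controlled ketone reduction), which sets the 3α-OH and the all-cis array of unit A.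

**Step 13**
Reactants: 19 (2R,3R,4R)-4,4′-bis(benzyloxy)-7,8-(diphenylmethylenedioxy)flavan-3-ol
Product: 20 (2R,3R,4R)-3,4,4′-tris(benzyloxy)-7,8-(diphenylmethylenedioxy)flavan
Conditions: NaH, BnBr, n-Bu4NI (cat.), DMF, 0 °C to rt
Reagents that add atoms: benzyl bromide, BrCc1ccccc1
Why: Williamson etherification caps the 3-OH so that unit A has no free hydroxyl to compete with its C6 as the nucleophile in step 14.

**Step 14**
Reactants: 16 (2R,3S,4S)-4′-benzyloxy-7,8-(diphenylmethylenedioxy)-3,4-epoxyflavan, 20 (2R,3R,4R)-3,4,4′-tris(benzyloxy)-7,8-(diphenylmethylenedioxy)flavan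
Product: 21 protected dimer oritin-(4α→6)-epioritin-4α-ol
Conditions: 20 (2 equiv, excess recovered), BF3·OEt2 (10 mol %), CH2Cl2, −78 °C
Reagents that add atoms: none
Why: The BF3-activated epoxide is opened at benzylic C4 by C6 of 20 (ortho to O7, para to O1) in a Friedel–Crafts epoxide–arene alkylation, and attack anti to the epoxide oxygen gives the 4α (3,4-trans) interflavanyl bond and the 3β-OH of unit B.

**Step 15**
Reactants: 21 protected dimer oritin-(4α→6)-epioritin-4α-ol
Product: 22 bromo dimer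
Conditions: NBS (1.05 equiv), CH2Cl2, −78 to −30 °C
Reagents that add atoms: N-bromosuccinimide, O=C1CCC(=O)N1Br
Why: Electrophilic aromatic bromination goes to C6 of unit B, the only unhindered free ring position activated by two oxygens (ortho to O7, para to O1), and gives the handle for metalation.

**Step 16**
Reactants: 16 (2R,3S,4S)-4′-benzyloxy-7,8-(diphenylmethylenedioxy)-3,4-epoxyflavan
Product: 23 (2R,3R,4R)-4′-benzyloxy-4-(benzylsulfanyl)-7,8-(diphenylmethylenedioxy)flavan-3-ol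
Conditions: BnSH (1.5 equiv), Et3N (0.2 equiv), THF, 0 °C
Reagents that add atoms: benzyl mercaptan, SCc1ccccc1
Why: Thiolate SN2 opening of the epoxide at benzylic C4 (trans-diaxial) gives the 4α-benzylsulfanyl 3β-alcohol.

**Step 17**
Reactants: 23 (2R,3R,4R)-4′-benzyloxy-4-(benzylsulfanyl)-7,8-(diphenylmethylenedioxy)flavan-3-ol
Product: 24 (2R,4R)-4′-benzyloxy-4-(benzylsulfanyl)-7,8-(diphenylmethylenedioxy)flavan-3-one
Conditions: Dess–Martin periodinane, CH2Cl2, 0 °C
Reagents that add atoms: none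
Why: Dess–Martin oxidation tolerates the sulfide and gives the 2,4-cis 3-ketone with both flanking groups on the α-face.

**Step 18**
Reactants: 22 bromo dimer, 24 (2R,4R)-4′-benzyloxy-4-(benzylsulfanyl)-7,8-(diphenylmethylenedioxy)flavan-3-one
Product: 26 tertiary carbinol (3β-aryl-flavan-3α-ol), via dilithio species 25 (not isolated)
Conditions: t-BuLi (3.1 equiv), THF, −78 °C; then added to 24 pre-stirred with anhydrous CeCl3 (1.5 equiv) in THF, −78 to −40 °C; aq. NH4Cl
Reagents that add atoms: none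
Why: Bromine–lithium exchange (the first equivalent of t-BuLi deprotonates the 3-OH) gives the aryllithium, which adds to the CeCl3-activated ketone (CeCl3-mediated 1,2-addition that suppresses enolisation) from the β-face opposite the 2-aryl and 4-benzylsulfanyl groups, so the aryl group ends 3β and the hydroxyl 3α.

**Step 19**
Reactants: 26 tertiary carbinol (3β-aryl-flavan-3α-ol)
Product: 28 protected trimer oritin-(4β→6)-oritin-(4α→6)-epioritin-4α-ol, via ketone 27 (not isolated)
Conditions: AgBF4 (1.3 equiv), 2,6-di-tert-butyl-4-methylpyridine (2 equiv), 4 Å MS, CH2Cl2, −78 to −45 °C; then NaBH4, MeOH/THF, −78 °C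
Reagents that add atoms: none
Why: Proposed new method: thiophilic AgBF4 removes the 4-benzylsulfanyl group of unit C as AgSBn, and the flavan-4-yl cation (stabilised by O1 and the para 7-oxygen) is quenched by a suprafacial 1,2-shift of the electron-rich aryl group (C6 of unit B) from C3 to C4, driven by formation of the C3 carbonyl; the closest known reactions are the AgBF4-promoted ionisation of 4-benzylsulfanylflavan-3-ols and the semipinacol 1,2-aryl shift of α-hydroxy benzylic cations; because the aryl group sits on the β-face of C3 it can only arrive on the β-face of C4, which sets the 4β (3,4-cis) interflavanyl bond stereospecifically, the hindered pyridine prevents acid epimerisation of the ketone, and borohydride then attacks C3 from the α-face, anti to the pseudo-axial 4β-aryl group, to give the 3β-alcohol.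

**Step 20**
Reactants: 28 protected trimer oritin-(4β→6)-oritin-(4α→6)-epioritin-4α-ol
Product: 29 oritin-(4β→6)-oritin-(4α→6)-epioritin-4α-ol (target CNP0140823.3)
Conditions: H2 (1 atm), Pd(OH)2/C, THF/MeOH, rt
Reagents that add atoms: none
Why: Catalytic hydrogenolysis cleaves the five benzyl ethers and three diphenylmethylene ketals in one operation; under neutral conditions the PhCH2–O bonds should cleave in preference to the hindered flavan C4–O bond, and no stereocentre is touched.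

**Compound list**
1 | catechol | Oc1ccccc1O | starting material
2 | 2,2-diphenyl-1,3-benzodioxole | c1ccc2OC(c3ccccc3)(c3ccccc3)Oc2c1 | intermediate
3 | (2,2-diphenyl-1,3-benzodioxol-4-yl)lithium | [Li]c1cccc2OC(c3ccccc3)(c3ccccc3)Oc12 | intermediate
4 | dimethyl (2,2-diphenyl-1,3-benzodioxol-4-yl)boronate | COB(OC)c1cccc2OC(c3ccccc3)(c3ccccc3)Oc12 | intermediate
5 | 2,2-diphenyl-1,3-benzodioxol-4-ol | Oc1cccc2OC(c3ccccc3)(c3ccccc3)Oc12 | intermediate
6 | propiolic acid | C#CC(=O)O | starting material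
7 | 2,2-diphenyl-1,3-benzodioxol-4-yl propiolate | C#CC(=O)Oc1cccc2OC(c3ccccc3)(c3ccccc3)Oc12 | intermediate
8 | 7,8-(diphenylmethylenedioxy)coumarin | O=C1C=Cc2ccc3OC(c4ccccc4)(c4ccccc4)Oc3c2O1 | intermediate
9 | 7,8-(diphenylmethylenedioxy)-2H-chromen-2-ol (lactol, racemic) | OC1C=Cc2ccc3OC(c4ccccc4)(c4ccccc4)Oc3c2O1 | intermediate
10 | 2-ethoxy-7,8-(diphenylmethylenedioxy)-2H-chromene (racemic) | CCOC1C=Cc2ccc3OC(c4ccccc4)(c4ccccc4)Oc3c2O1 | intermediate
11 | 4-bromophenol | Oc1ccc(Br)cc1 | starting material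
12 | 1-(benzyloxy)-4-bromobenzene | Brc1ccc(OCc2ccccc2)cc1 | intermediate
13 | [4-(benzyloxy)phenyl]magnesium bromide | Br[Mg]c1ccc(OCc2ccccc2)cc1 | intermediate
14 | diethyl [4-(benzyloxy)phenyl]boronate | CCOB(OCC)c1ccc(OCc2ccccc2)cc1 | intermediate
15 | (2S)-4′-benzyloxy-7,8-(diphenylmethylenedioxy)flav-3-ene, i.e. (2S)-2-[4-(benzyloxy)phenyl]-7,8-(diphenylmethylenedioxy)-2H-chromene | c1ccccc1COc1ccc([C@H]2Oc3c(ccc4OC(c5ccccc5)(c5ccccc5)Oc34)C=C2)cc1 | intermediate
16 | (2R,3S,4S)-4′-benzyloxy-7,8-(diphenylmethylenedioxy)-3,4-epoxyflavan (epoxide oxygen trans to the 2-aryl group) | c1ccccc1COc1ccc([C@H]2Oc3c(ccc4OC(c5ccccc5)(c5ccccc5)Oc34)[C@@H]5O[C@H]25)cc1 | intermediate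
17 | (2R,3S,4R)-4,4′-bis(benzyloxy)-7,8-(diphenylmethylenedioxy)flavan-3-ol (2,3-trans-3,4-trans) | c1ccccc1COc1ccc([C@H]2Oc3c(ccc4OC(c5ccccc5)(c5ccccc5)Oc34)[C@@H](OCc5ccccc5)[C@@H]2O)cc1 | intermediate
18 | (2R,4R)-4,4′-bis(benzyloxy)-7,8-(diphenylmethylenedioxy)flavan-3-one (2,4-cis) | c1ccccc1COc1ccc([C@H]2Oc3c(ccc4OC(c5ccccc5)(c5ccccc5)Oc34)[C@@H](OCc5ccccc5)C2=O)cc1 | intermediate
19 | (2R,3R,4R)-4,4′-bis(benzyloxy)-7,8-(diphenylmethylenedioxy)flavan-3-ol (2,3-cis-3,4-cis) | c1ccccc1COc1ccc([C@H]2Oc3c(ccc4OC(c5ccccc5)(c5ccccc5)Oc34)[C@@H](OCc5ccccc5)[C@H]2O)cc1 | intermediate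
20 | (2R,3R,4R)-3,4,4′-tris(benzyloxy)-7,8-(diphenylmethylenedioxy)flavan (protected unit A, all-cis) | c1ccccc1COc1ccc([C@H]2Oc3c(ccc4OC(c5ccccc5)(c5ccccc5)Oc34)[C@@H](OCc5ccccc5)[C@H]2OCc2ccccc2)cc1 | intermediate
21 | 4′-O-benzyl-7,8-O-(diphenylmethylene)oritin-(4α→6)-3,4,4′-tri-O-benzyl-7,8-O-(diphenylmethylene)epioritin-4α-ol; unit B 2α-aryl, 3β-OH, 4α-aryl; unit A 2α-aryl, 3α-OBn, 4α-OBn | c1ccccc1COc1ccc([C@H]2Oc3c(cc([C@@H]4c5ccc8OC(c9ccccc9)(c9ccccc9)Oc8c5O[C@H](c5ccc(OCc8ccccc8)cc5)[C@H]4O)c8OC(c9ccccc9)(c9ccccc9)Oc38)[C@@H](OCc4ccccc4)[C@H]2OCc2ccccc2)cc1 | intermediate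
22 | 21 carrying bromine at C6 of unit B | c1ccccc1COc1ccc([C@H]2Oc3c(cc([C@@H]4c5cc(Br)c8OC(c9ccccc9)(c9ccccc9)Oc8c5O[C@H](c5ccc(OCc8ccccc8)cc5)[C@H]4O)c8OC(c9ccccc9)(c9ccccc9)Oc38)[C@@H](OCc4ccccc4)[C@H]2OCc2ccccc2)cc1 | intermediate
23 | (2R,3R,4R)-4′-benzyloxy-4-(benzylsulfanyl)-7,8-(diphenylmethylenedioxy)flavan-3-ol (2,3-trans-3,4-trans) | c1ccccc1COc1ccc([C@H]2Oc3c(ccc4OC(c5ccccc5)(c5ccccc5)Oc34)[C@@H](SCc5ccccc5)[C@@H]2O)cc1 | intermediate
24 | (2R,4R)-4′-benzyloxy-4-(benzylsulfanyl)-7,8-(diphenylmethylenedioxy)flavan-3-one (2,4-cis) | c1ccccc1COc1ccc([C@H]2Oc3c(ccc4OC(c5ccccc5)(c5ccccc5)Oc34)[C@@H](SCc5ccccc5)C2=O)cc1 | intermediate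
25 | dilithio species from 22: lithium at C6 of unit B, lithium 3-alkoxide of unit B | c1ccccc1COc1ccc([C@H]2Oc3c(cc([C@@H]4c5cc([Li])c8OC(c9ccccc9)(c9ccccc9)Oc8c5O[C@H](c5ccc(OCc8ccccc8)cc5)[C@H]4O[Li])c8OC(c9ccccc9)(c9ccccc9)Oc38)[C@@H](OCc4ccccc4)[C@H]2OCc2ccccc2)cc1 | intermediate
26 | tertiary carbinol: C6 of unit B of 21 bonded to C3 of (2R)-4′-benzyloxy-4α-(benzylsulfanyl)-3α-hydroxy-7,8-(diphenylmethylenedioxy)flavan (aryl 3β; 2-aryl, 3-OH and 4-SBn all α) | c1ccccc1COc1ccc([C@H]2Oc3c(cc([C@@H]4c5cc([C@@]6(O)[C@H](SCc7ccccc7)c7ccc8OC(c9ccccc9)(c9ccccc9)Oc8c7O[C@@H]6c7ccc(OCc8ccccc8)cc7)c8OC(c9ccccc9)(c9ccccc9)Oc8c5O[C@H](c5ccc(OCc8ccccc8)cc5)[C@H]4O)c8OC(c9ccccc9)(c9ccccc9)Oc38)[C@@H](OCc4ccccc4)[C@H]2OCc2ccccc2)cc1 | intermediate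
27 | 3-ketone: (2R)-4′-benzyloxy-7,8-(diphenylmethylenedioxy)-3-oxoflavan-4β-yl group at C6 of unit B of 21 (2,4-trans in unit C) | c1ccccc1COc1ccc([C@H]2Oc3c(cc([C@@H]4c5cc([C@H]6c7ccc8OC(c9ccccc9)(c9ccccc9)Oc8c7O[C@H](c7ccc(OCc8ccccc8)cc7)C6=O)c8OC(c9ccccc9)(c9ccccc9)Oc8c5O[C@H](c5ccc(OCc8ccccc8)cc5)[C@H]4O)c8OC(c9ccccc9)(c9ccccc9)Oc38)[C@@H](OCc4ccccc4)[C@H]2OCc2ccccc2)cc1 | intermediate
28 | 4′-O-benzyl-7,8-O-(diphenylmethylene)oritin-(4β→6)-4′-O-benzyl-7,8-O-(diphenylmethylene)oritin-(4α→6)-3,4,4′-tri-O-benzyl-7,8-O-(diphenylmethylene)epioritin-4α-ol | c1ccccc1COc1ccc([C@H]2Oc3c(cc([C@@H]4c5cc([C@H]6c7ccc8OC(c9ccccc9)(c9ccccc9)Oc8c7O[C@H](c7ccc(OCc8ccccc8)cc7)[C@H]6O)c8OC(c9ccccc9)(c9ccccc9)Oc8c5O[C@H](c5ccc(OCc8ccccc8)cc5)[C@H]4O)c8OC(c9ccccc9)(c9ccccc9)Oc38)[C@@H](OCc4ccccc4)[C@H]2OCc2ccccc2)cc1 | intermediate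
29 | oritin-(4β→6)-oritin-(4α→6)-epioritin-4α-ol; unit C (2R,3S,4S), unit B (2R,3S,4R), unit A (2R,3R,4R) | Oc1ccc([C@H]2Oc3c(cc([C@@H]4c5cc([C@H]6c7ccc(O)c(O)c7O[C@H](c7ccc(O)cc7)[C@H]6O)c(O)c(O)c5O[C@H](c5ccc(O)cc5)[C@H]4O)c(O)c3O)[C@@H](O)[C@H]2O)cc1 | target

**Step count and risk**
Total steps: 20. Longest linear sequence: 16 steps (steps 1–5, 8–15, 18–20).

Three steps most likely to fail:

Step 19 (the proposed 1,2-aryl shift). The risks are ionisation at the tertiary C3 carbinol instead of C4, competing migration of C2 (ring contraction), and epimerisation of ketone 27 before it is reduced. The fallback uses known chemistry and sets out from 21 and 23: the bond is formed directly by thiophile-promoted flavan-4-yl cation coupling (AgBF4, 2,6-di-tert-butyl-4-methylpyridine, THF/CH2Cl2, 0 °C, 21 in excess). C6 of unit B attacks C4 of the cation from both faces, and the 3,4-cis product is expected to be the minor isomer. It is 28 itself and is separated by preparative HPLC from the 3,4-trans isomer, the 4α-epimer of 28 F3. The route is rejoined at 28; steps 15, 17 and 18 are then not needed.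

Step 14 (epoxide–arene coupling). The risks are Lewis-acid rearrangement or oligomerisation of epoxide 16 and partial ionisation of the 4-OBn group of 20. The fallback sets out from 20 and 23: thioether 23 is ionised with AgBF4 (2,6-di-tert-butyl-4-methylpyridine, THF, 0 °C) in the presence of excess 20. Attack anti to the free 3β-OH gives 21 as the major product, and the minor 3,4-cis isomer, the 4β-epimer of 21 F2, is removed by chromatography. The route is rejoined at 21.

Step 8 (catalytic asymmetric arylation). The risk is low enantioselectivity or rate with this trioxygenated acetal and an aryl boronate. The fallback sets out from 10 and 14: the same boronate addition is promoted by achiral BF3·OEt2 (CH2Cl2, −40 °C) to give racemic 4′-benzyloxy-7,8-(diphenylmethylenedioxy)flav-3-ene F1, which is resolved by preparative chiral SFC. The (2S)-enantiomer rejoins the route at 15.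

**Further compounds**
F1 | step 8 | racemic 4′-benzyloxy-7,8-(diphenylmethylenedioxy)flav-3-ene | c1ccccc1COc1ccc(C2Oc3c(ccc4OC(c5ccccc5)(c5ccccc5)Oc34)C=C2)cc1
F2 | step 14 | 4β-epimer of 21 (unit B 3,4-cis) | c1ccccc1COc1ccc([C@H]2Oc3c(cc([C@H]4c5ccc8OC(c9ccccc9)(c9ccccc9)Oc8c5O[C@H](c5ccc(OCc8ccccc8)cc5)[C@H]4O)c8OC(c9ccccc9)(c9ccccc9)Oc38)[C@@H](OCc4ccccc4)[C@H]2OCc2ccccc2)cc1
F3 | step 19 | 4α-epimer of 28 (unit C 3,4-trans) | c1ccccc1COc1ccc([C@H]2Oc3c(cc([C@@H]4c5cc([C@@H]6c7ccc8OC(c9ccccc9)(c9ccccc9)Oc8c7O[C@H](c7ccc(OCc8ccccc8)cc7)[C@H]6O)c8OC(c9ccccc9)(c9ccccc9)Oc8c5O[C@H](c5ccc(OCc8ccccc8)cc5)[C@H]4O)c8OC(c9ccccc9)(c9ccccc9)Oc38)[C@@H](OCc4ccccc4)[C@H]2OCc2ccccc2)cc1
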